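**Retrosynthetic overview**
1. Last, the two tropolone hydroxyls are unmasked from methyl ethers (step 16). Before that, pyran rings B and C are closed together: the C2 and C2' alkoxides each displace the methoxy group on ring carbon 4 of the neighbouring seven-membered ring, forming O1–A4 and O1'–D4 (step 15).
2. The key disconnection is C4–A5 and C4'–D5. Both bonds are made in one flask by 9-BBN hydroboration of a tetraene bis(silyl ether) and double B-alkyl Suzuki coupling with two equivalents of one bromotroponoid; the hydroboration also sets C3.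
3. The feature used: rings A and D are the same 6-methyltropolone (locants: carbonyl carbon 1, hydroxyl carbon 2). Each is joined through ring carbon 5, which lies between the oxygen-bearing carbon 4 and the methyl-bearing carbon 6, to a CH2 group (C4, C4') of a chain that is pseudo-C2-symmetric about the C2–(E,E)-diene–C2' diol.
4. Tetraene 19 comes from fumaraldehyde bis(dimethyl acetal): dienal mono-acetal, then two catalyst-controlled alkenylzinc additions (vinyl, then isopropenyl), each followed by silylation.
5. Bromotroponoid 7 comes from 2-methylanisole: Birch reduction, dibromocarbene addition, dihydroxylation, oxidation with cyclopropane ring expansion, O-methylation. Ring order: seven-membered rings A and D first (as 7), then pyrans B and C together.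

Key step: step 13

Remark: the alkenylzinc additions are assumed to follow the usual sense of the isoborneol amino alcohols (the (2S)-ligand sends the zinc-bound group to the Si face of an aldehyde), so the (2R)-ligand is used for Re-face delivery in steps 8 and 11.
Remark: tropolone 6 is a tautomeric pair and its O-methylation is assumed to give both regioisomeric ethers; 7 is the one separated and carried on.

**Bromotroponoid**

Step 1
Reactants: 1 2-methylanisole
Product: 2 1-methoxy-2-methylcyclohexa-1,4-diene
Conditions: Li, NH3(l), THF, t-BuOH, –78 to –33 °C; then H2O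
Reagents that add atoms: none
Why: Birch reduction protonates the ring ortho and meta to the donor groups, so the methoxy- and methyl-bearing carbons stay together on one tetrasubstituted enol-ether double bond.

Step 2
Reactants: 2 1-methoxy-2-methylcyclohexa-1,4-diene
Product: 3 7,7-dibromo-1-methoxy-6-methylbicyclo[4.1.0]hept-3-ene (racemic, cis-fused)
Conditions: CHBr3 (1.1 equiv), KOtBu, pentane, –20 to 0 °C
Reagents that add atoms: bromoform, BrC(Br)Br
Why: Dibromocarbene from α-elimination of bromoform is electrophilic and should add in a [2+1] cycloaddition to the electron-rich tetrasubstituted enol ether much faster than to the plain disubstituted alkene, the cis ring fusion following from syn addition.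

Step 3
Reactants: 3 7,7-dibromo-1-methoxy-6-methylbicyclo[4.1.0]hept-3-ene
Product: 4 7,7-dibromo-1-methoxy-6-methylbicyclo[4.1.0]heptane-3,4-diol (racemic cis-diol)
Conditions: OsO4 (cat.), NMO, acetone–H2O, 0 °C to rt
Reagents that add atoms: N-methylmorpholine N-oxide, C[N+]1([O-])CCOCC1; water, O
Why: Catalytic osmium tetroxide syn-dihydroxylation of the only remaining alkene gives a cis-diol whose configuration is immaterial because both carbinol carbons and both ring-fusion carbons become sp2 in step 4.

Step 4
Reactants: 4 7,7-dibromo-1-methoxy-6-methylbicyclo[4.1.0]heptane-3,4-diol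
Product: 6 5-bromo-2-hydroxy-4-methoxy-6-methylcyclohepta-2,4,6-trien-1-one, via bicyclic 1,2-diketone 5 (not isolated)
Conditions: TFAA, DMSO, CH2Cl2, –78 °C; then Et3N, –78 °C to rt
Reagents that add atoms: none
Why: Swern-type oxidation with anhydride-activated DMSO gives the 1,2-diketone, whose enolate opens the cyclopropane with loss of bromide (vinylogous E1cB, a cyclopropyl-to-allyl ring expansion), and tautomerisation then gives the tropolone with bromine on the former carbene carbon between the methoxy- and methyl-bearing carbons.

Step 5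
Reactants: 6 5-bromo-2-hydroxy-4-methoxy-6-methylcyclohepta-2,4,6-trien-1-one
Product: 7 5-bromo-2,4-dimethoxy-6-methylcyclohepta-2,4,6-trien-1-one
Conditions: MeI, K2CO3, acetone, rt; chromatography
Reagents that add atoms: iodomethane, CI
Why: Williamson O-alkylation of the tropolonate should favour the oxygen in direct vinylogous conjugation with the 4-methoxy group, and the regioisomeric ether (5-bromo-2,6-dimethoxy-4-methyl) that also forms is removed by chromatography.

**Tetraene**

Step 6
Reactants: 8 (E)-1,1,4,4-tetramethoxybut-2-ene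
Product: 9 (E)-4,4-dimethoxybut-2-enal
Conditions: Amberlyst-15 (cat.), acetone, H2O (1 equiv), rt
Reagents that add atoms: water, O
Why: Acid-catalysed acetal hydrolysis should stop after one end, because the remaining acetal is then conjugated to an enal and ionises far more slowly.

Step 7
Reactants: 9 (E)-4,4-dimethoxybut-2-enal
Product: 10 (2E,4E)-6,6-dimethoxyhexa-2,4-dienal
Conditions: Ph3P=CHCHO (1.0 equiv), toluene, 50 °C
Reagents that add atoms: (triphenylphosphoranylidene)acetaldehyde, O=CC=P(c1ccccc1)(c1ccccc1)c1ccccc1
Why: Wittig olefination with a stabilised ylide gives the new (E)-alkene, and the product dienal is less electrophilic than 9, which limits a second homologation.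

Step 8
Reactants: 10 (2E,4E)-6,6-dimethoxyhexa-2,4-dienal; 11 vinylmagnesium bromide
Product: 13 (3R,4E,6E)-8,8-dimethoxyocta-1,4,6-trien-3-ol, via divinylzinc 12 (not isolated)
Conditions: ZnCl2, THF, 0 °C; 1,4-dioxane, filter, solvent switched to toluene; (2R)-(+)-3-exo-morpholinoisoborneol [(+)-MIB] (10 mol %), –20 to 0 °C; aq. NH4Cl
Reagents that add atoms: none
Why: Amino-alcohol-catalysed enantioselective 1,2-addition of a dialkenylzinc to an aldehyde, in which the chiral zinc aminoalkoxide delivers vinyl to the Re face of the enal and so sets the R carbinol (later C2').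

Step 9
Reactants: 13 (3R,4E,6E)-8,8-dimethoxyocta-1,4,6-trien-3-ol
Product: 14 triethyl{[(3R,4E,6E)-8,8-dimethoxyocta-1,4,6-trien-3-yl]oxy}silane
Conditions: TESCl, imidazole, DMF, 0 °C
Reagents that add atoms: chlorotriethylsilane, CC[Si](Cl)(CC)CC
Why: Imidazole-promoted silylation of a secondary alcohol under basic conditions that leave the acetal and the acid-sensitive bis-allylic carbinol untouched.

Step 10
Reactants: 14 triethyl{[(3R,4E,6E)-8,8-dimethoxyocta-1,4,6-trien-3-yl]oxy}silane
Product: 15 (2E,4E,6R)-6-(triethylsilyloxy)octa-2,4,7-trienal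
Conditions: PPTS (cat.), acetone–H2O, 0 °C to rt
Reagents that add atoms: water, O
Why: The dimethyl acetal of a dienal ionises to a dienyl-stabilised oxocarbenium ion under very mild acid, so acetal hydrolysis should outrun cleavage of the secondary TES ether.

Step 11
Reactants: 15 (2E,4E,6R)-6-(triethylsilyloxy)octa-2,4,7-trienal; 16 isopropenylmagnesium bromide
Product: 18 (3S,4E,6E,8R)-2-methyl-8-(triethylsilyloxy)deca-1,4,6,9-tetraen-3-ol, via diisopropenylzinc 17 (not isolated)
Conditions: ZnCl2, THF, 0 °C; 1,4-dioxane, filter, solvent switched to toluene; (+)-MIB (10 mol %), –20 to 0 °C; aq. NH4Cl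
Reagents that add atoms: none
Why: The same amino-alcohol-catalysed alkenylzinc addition, again to the Re face under ligand control (the remote C8 centre has no influence), sets the carbinol that becomes C2, its descriptor being S only because isopropenyl outranks the dienyl chain.

Step 12
Reactants: 18 (3S,4E,6E,8R)-2-methyl-8-(triethylsilyloxy)deca-1,4,6,9-tetraen-3-ol
Product: 19 (3S,4E,6E,8R)-2-methyldeca-1,4,6,9-tetraene-3,8-diol bis(triethylsilyl ether)
Conditions: TESCl, imidazole, DMF, 0 °C
Reagents that add atoms: chlorotriethylsilane, CC[Si](Cl)(CC)CC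
Why: Imidazole-promoted silylation as in step 9, giving the bis-allylic tetraene with both carbinols masked.

**Union and end game**

Step 13
Reactants: 19 (3S,4E,6E,8R)-2-methyldeca-1,4,6,9-tetraene-3,8-diol bis(triethylsilyl ether); 7 5-bromo-2,4-dimethoxy-6-methylcyclohepta-2,4,6-trien-1-one (2.3 equiv)
Product: 21 5,5'-[(2R,3R,4E,6E,8R)-2-methyl-3,8-bis(triethylsilyloxy)deca-4,6-diene-1,10-diyl]bis(2,4-dimethoxy-6-methylcyclohepta-2,4,6-trien-1-one), via bis(B-alkyl-9-BBN) adduct 20 (not isolated)
Conditions: 9-BBN (2.4 equiv), THF, 0 °C to rt; aq. Cs2CO3; then 7, PdCl2(dppf) (10 mol %), AsPh3 (20 mol %), DMF, rt to 50 °C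
Reagents that add atoms: none
Why: 9-BBN adds B–H across the vinyl and isopropenyl termini in a four-centre syn addition with boron on the terminal carbons, and the two primary alkylboranes of 20 are coupled without isolation: PdCl2(dppf), a divalent palladium precatalyst, is reduced in the flask to zerovalent palladium, which inserts into the C5–Br bond of 7, the base-activated borane transfers its primary alkyl group, and reductive elimination forms C4–A5 and C4'–D5. The closest known reaction type is the 9-BBN hydroboration/B-alkyl Suzuki–Miyaura coupling of a terminal alkene with a vinyl or aryl bromide, used here twice on one substrate. No ring is closed in this step. The one new stereocentre, C3, is set by acyclic 1,2-induction from the C2 silyloxy centre: the bulky borane attacks the isopropenyl group in the conformer that keeps the allylic hydrogen next to the incoming boron and the dienyl chain anti to it, which should give the 2,3-anti (3R) arrangement known for 9-BBN with 2-substituted allylic ethers. The step needs chemoselectivity for the two terminal alkenes over the internal (E,E)-diene, which the steric demand of 9-BBN toward 1,2-disubstituted and conjugated alkenes secures, and terminal regioselectivity, which also keeps boron γ rather than β to the silyloxy groups so that no β-elimination is possible. Because the bromide is flanked by methoxy and methyl groups, transmetalation of the β-branched C4 borane is expected to be the slow event, hence the AsPh3 co-ligand and gentle heating.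

Step 14
Reactants: 21 bis(dimethoxytroponoid) diene bis(triethylsilyl ether)
Product: 22 5,5'-[(2R,3R,4E,6E,8R)-3,8-dihydroxy-2-methyldeca-4,6-diene-1,10-diyl]bis(2,4-dimethoxy-6-methylcyclohepta-2,4,6-trien-1-one)
Conditions: HF·pyridine, pyridine, THF, 0 °C to rt
Reagents that add atoms: none
Why: Fluoride-driven Si–O cleavage of the two secondary TES ethers under pyridine-buffered conditions that should neither ionise the dienylic carbinols nor generate alkoxide prematurely.

Step 15
Reactants: 22 open-chain bis(dimethoxytroponoid) diol
Product: 23 (2R,3R)-8-methoxy-2-{(1E,3E)-4-[(2R)-8-methoxy-5-methyl-7-oxo-2,3,4,7-tetrahydrocyclohepta[b]pyran-2-yl]buta-1,3-dien-1-yl}-3,5-dimethyl-3,4-dihydrocyclohepta[b]pyran-7(2H)-one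
Conditions: NaH (2.5 equiv), THF (0.01 M), 0 °C to rt; aq. work-up
Reagents that add atoms: none
Why: Intramolecular nucleophilic vinylic substitution by addition–elimination (6-exo), in which each alkoxide adds to the methoxy-bearing ring carbon 4, the end of the O=C1–C7=C6–C5=C4 doubly vinylogous ester, and the resulting dienolate expels methoxide; the carbinol C–O bonds are not broken, so C2 and C2' keep their configuration and ring B is 2,3-trans.

Step 16
Reactants: 23 bis-pyran bis(methyl ether)
Product: 24 (2R,3R)-8-hydroxy-2-{(1E,3E)-4-[(2R)-8-hydroxy-5-methyl-7-oxo-2,3,4,7-tetrahydrocyclohepta[b]pyran-2-yl]buta-1,3-dien-1-yl}-3,5-dimethyl-3,4-dihydrocyclohepta[b]pyran-7(2H)-one (CNP0332980.1)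
Conditions: 2 M aq. LiOH, THF, 45 °C; then 1 M HCl to pH 5, 0 °C
Reagents that add atoms: lithium hydroxide, [Li+].[OH-]
Why: Alkaline hydrolysis of a 2-methoxytropone (a vinylogous methyl ester) by hydroxide addition–elimination at ring carbon 2, the most electrophilic ring position, after which the electron-rich tropolonate should resist attack at the pyran-bearing carbon, while the allylic ethers and the diene are inert to base.

**Compound list**
1 | 2-methylanisole | COc1ccccc1C | starting material
2 | 1-methoxy-2-methylcyclohexa-1,4-diene | COC1=C(C)CC=CC1 | intermediate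
3 | 7,7-dibromo-1-methoxy-6-methylbicyclo[4.1.0]hept-3-ene (racemic, cis-fused; one enantiomer drawn) | CO[C@]12CC=CC[C@@]1(C)C2(Br)Br | intermediate
4 | 7,7-dibromo-1-methoxy-6-methylbicyclo[4.1.0]heptane-3,4-diol (racemic cis-diol; drawn with the hydroxyls on the face away from the CBr2 bridge) | CO[C@]12C[C@H](O)[C@H](O)C[C@@]1(C)C2(Br)Br | intermediate
5 | 7,7-dibromo-1-methoxy-6-methylbicyclo[4.1.0]heptane-3,4-dione (racemic) | CO[C@]12CC(=O)C(=O)C[C@@]1(C)C2(Br)Br | intermediate (not isolated)
6 | 5-bromo-2-hydroxy-4-methoxy-6-methylcyclohepta-2,4,6-trien-1-one | Cc1cc(=O)c(O)cc(OC)c1Br | intermediate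
7 | 5-bromo-2,4-dimethoxy-6-methylcyclohepta-2,4,6-trien-1-one | Cc1cc(=O)c(OC)cc(OC)c1Br | intermediate
8 | (E)-1,1,4,4-tetramethoxybut-2-ene | COC(OC)/C=C/C(OC)OC | starting material
9 | (E)-4,4-dimethoxybut-2-enal | COC(OC)/C=C/C=O | intermediate
10 | (2E,4E)-6,6-dimethoxyhexa-2,4-dienal | COC(OC)/C=C/C=C/C=O | intermediate
11 | vinylmagnesium bromide | C=C[Mg]Br | starting material
12 | divinylzinc | C=C[Zn]C=C | intermediate (not isolated)
13 | (3R,4E,6E)-8,8-dimethoxyocta-1,4,6-trien-3-ol | COC(OC)/C=C/C=C/[C@H](O)C=C | intermediate
14 | triethyl{[(3R,4E,6E)-8,8-dimethoxyocta-1,4,6-trien-3-yl]oxy}silane | COC(OC)/C=C/C=C/[C@H](O[Si](CC)(CC)CC)C=C | intermediate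
15 | (2E,4E,6R)-6-(triethylsilyloxy)octa-2,4,7-trienal | O=C/C=C/C=C/[C@H](O[Si](CC)(CC)CC)C=C | intermediate
16 | isopropenylmagnesium bromide | CC(=C)[Mg]Br | starting material
17 | diisopropenylzinc | CC(=C)[Zn]C(C)=C | intermediate (not isolated)
18 | (3S,4E,6E,8R)-2-methyl-8-(triethylsilyloxy)deca-1,4,6,9-tetraen-3-ol | C=C(C)[C@H](/C=C/C=C/[C@H](O[Si](CC)(CC)CC)C=C)O | intermediate
19 | (3S,4E,6E,8R)-2-methyldeca-1,4,6,9-tetraene-3,8-diol bis(triethylsilyl ether) | C=C(C)[C@H](/C=C/C=C/[C@H](O[Si](CC)(CC)CC)C=C)O[Si](CC)(CC)CC | intermediate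
20 | 1,10-bis(9-borabicyclo[3.3.1]nonan-9-yl)-2-methyl-3,8-bis(triethylsilyloxy)deca-4,6-diene (4E,6E; centres as in 21) | C(B1C2CCCC1CCC2)[C@@H](C)[C@H](/C=C/C=C/[C@H](O[Si](CC)(CC)CC)CCB1C2CCCC1CCC2)O[Si](CC)(CC)CC | intermediate (not isolated)
21 | 5,5'-[(2R,3R,4E,6E,8R)-2-methyl-3,8-bis(triethylsilyloxy)deca-4,6-diene-1,10-diyl]bis(2,4-dimethoxy-6-methylcyclohepta-2,4,6-trien-1-one) | Cc1cc(=O)c(OC)cc(OC)c1C[C@@H](C)[C@H](/C=C/C=C/[C@H](O[Si](CC)(CC)CC)CCc1c(C)cc(=O)c(OC)cc1OC)O[Si](CC)(CC)CC | intermediate
22 | 5,5'-[(2R,3R,4E,6E,8R)-3,8-dihydroxy-2-methyldeca-4,6-diene-1,10-diyl]bis(2,4-dimethoxy-6-methylcyclohepta-2,4,6-trien-1-one) | Cc1cc(=O)c(OC)cc(OC)c1C[C@@H](C)[C@H](/C=C/C=C/[C@H](O)CCc1c(C)cc(=O)c(OC)cc1OC)O | intermediate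
23 | (2R,3R)-8-methoxy-2-{(1E,3E)-4-[(2R)-8-methoxy-5-methyl-7-oxo-2,3,4,7-tetrahydrocyclohepta[b]pyran-2-yl]buta-1,3-dien-1-yl}-3,5-dimethyl-3,4-dihydrocyclohepta[b]pyran-7(2H)-one | Cc1cc(=O)c(OC)cc2c1C[C@@H](C)[C@H](/C=C/C=C/[C@H]1CCc3c(C)cc(=O)c(OC)cc3O1)O2 | intermediate
24 | (2R,3R)-8-hydroxy-2-{(1E,3E)-4-[(2R)-8-hydroxy-5-methyl-7-oxo-2,3,4,7-tetrahydrocyclohepta[b]pyran-2-yl]buta-1,3-dien-1-yl}-3,5-dimethyl-3,4-dihydrocyclohepta[b]pyran-7(2H)-one | Cc1cc(=O)c(O)cc2c1C[C@@H](C)[C@H](/C=C/C=C/[C@H]1CCc3c(C)cc(=O)c(O)cc3O1)O2 | target

**Step count**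
Total: 16 steps. Longest linear sequence: 11 steps (8 to 24: steps 6–12, then 13–16); the bromotroponoid branch adds 5 steps (1–5).

**Steps most likely to fail**

Step 13. Oxidative addition should be easy, but transmetalation and reductive elimination at a bromide flanked by methoxy and methyl groups may be slow. Protodeboronation or β-hydride elimination of the β-branched C4 borane, or arrest after one coupling, could then take over, and the anti selectivity of the hydroboration may be incomplete. The fallback sets out from 19 and keeps the same two bonds but changes the organometallic partner. The same double hydroboration is worked up oxidatively (NaBO3·4H2O) to the 1,10-diol corresponding to 21, 2-methyl-3,8-bis(triethylsilyloxy)deca-4,6-diene-1,10-diol F1, at which stage a minor C3 epimer can be removed. Appel iodination (I2, PPh3, imidazole) gives 1,10-diiodo-2-methyl-3,8-bis(triethylsilyloxy)deca-4,6-diene F2. Zinc insertion (Zn dust, LiCl, THF) gives the bis(iodozinc) reagent F3, used in the flask, and Negishi coupling with 7 (Pd(OAc)2, SPhos, THF–NMP) comes back to the route at 21.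

Step 15. Ring carbon 4 is less electrophilic than carbon 2, so the closure may be sluggish and intermolecular alkoxide attack at carbon 2 of another molecule (oligomeric ether exchange) could compete. The fallback sets out from diol 22 and comes back at 23 through the cationic manifold: catalytic PPTS or CSA with 5 Å molecular sieves in toluene at 60 °C. The O-protonated tropone (a hydroxytropylium ion) is attacked at carbon 4 by the neutral hydroxyl and methanol is lost, as in the acid-catalysed alkoxy exchange of vinylogous esters. No new isolated compound is involved.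

Step 8. Facial selectivity may be poor if magnesium salts or THF carried into the divinylzinc solution promote an uncatalysed background addition, which would erode the configuration of C2'. The fallback sets out from 10 and 11 and comes back at 13. Direct Grignard addition gives racemic (4E,6E)-8,8-dimethoxyocta-1,4,6-trien-3-ol F4. Lipase-catalysed acylation (immobilised Candida antarctica lipase B, vinyl acetate, hexane) should, by the usual empirical rule for secondary alcohols (vinyl as the medium group, dienyl as the large group), convert the R enantiomer into (3R,4E,6E)-8,8-dimethoxyocta-1,4,6-trien-3-yl acetate F5. This is separated from the unreacted S alcohol and methanolysed (K2CO3, MeOH) to 13.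

**Further compounds**
F1 | step 13 | (4E,6E)-2-methyl-3,8-bis(triethylsilyloxy)deca-4,6-diene-1,10-diol (centres as in 21) | OC[C@@H](C)[C@H](/C=C/C=C/[C@H](O[Si](CC)(CC)CC)CCO)O[Si](CC)(CC)CC
F2 | step 13 | (4E,6E)-1,10-diiodo-2-methyl-3,8-bis(triethylsilyloxy)deca-4,6-diene (centres as in 21) | IC[C@@H](C)[C@H](/C=C/C=C/[C@H](O[Si](CC)(CC)CC)CCI)O[Si](CC)(CC)CC
F3 | step 13 | bis(iodozinc) reagent from F2, (4E,6E)-2-methyl-3,8-bis(triethylsilyloxy)deca-4,6-diene-1,10-diylbis(zinc iodide) | I[Zn]C[C@@H](C)[C@H](/C=C/C=C/[C@H](O[Si](CC)(CC)CC)CC[Zn]I)O[Si](CC)(CC)CC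
F0 | step 15 | none | none
F4 | step 8 | racemic (4E,6E)-8,8-dimethoxyocta-1,4,6-trien-3-ol | COC(OC)/C=C/C=C/C(O)C=C
F5 | step 8 | (3R,4E,6E)-8,8-dimethoxyocta-1,4,6-trien-3-yl acetate | COC(OC)/C=C/C=C/[C@H](OC(C)=O)C=C
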